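The trans-decalin is not made by polyene cyclisation but by one type 1 intramolecular Diels–Alder reaction that closes rings A and B together: it forms C1–C2 and the crowded ring-fusion bond C5–C10, creating the quaternary C10 and the C5 stereocentre at once. The step exploits that C10–C1 of ring A can be an isopropenyl alkene and C2–C5 an (E)-diene whose C4 already bears one methyl. The precursor is therefore an acyclic triene, diene and dienophile joined by C6–C9, with the C8 carbinol, C9 and C13 stereocentres in place from (S)-citronellol and a Sharpless asymmetric epoxidation. The C3=C4 alkene left behind then accepts the second C4 methyl by hydromethylation.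

Key step: step 9

Remark: labdane numbering is used throughout (ring A = C1–C5 and C10, ring B = C5–C10, side chain C11–C15 with C16 on C13, C17 on C8, C18/C19 on C4, C20 on C10), the target is read as the (5S,8R,9R,10S,13S) isomer, and reagent 17 is assumed to be made beforehand by condensing octane-1-sulfonohydrazide with formaldehyde.

Step 1
Reactants: 1 (S)-citronellol
Product: 2 (S)-citronellyl tert-butyldimethylsilyl ether
Conditions: TBSCl, imidazole, CH2Cl2, 0 °C to rt
Reagents that add atoms: tert-butyldimethylsilyl chloride, CC(C)(C)[Si](C)(C)Cl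
Why: Imidazole-promoted silylation masks the primary O15 hydroxyl against the later organometallic steps and leaves the C13 stereocentre untouched.

Step 2
Reactants: 2 (S)-citronellyl tert-butyldimethylsilyl ether
Product: 3 (2E,6S)-allylic alcohol
Conditions: SeO2 (cat.), t-BuOOH, CH2Cl2, rt
Reagents that add atoms: tert-butyl hydroperoxide, CC(C)(C)OO
Why: Riley allylic oxidation (ene reaction then [2,3]-sigmatropic shift) should hydroxylate only the (E)-methyl of the trisubstituted alkene, giving the (E)-allylic alcohol whose carbinol carbon becomes C7.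

Step 3
Reactants: 3 (2E,6S)-allylic alcohol
Product: 4 (2R,3R)-epoxy alcohol
Conditions: Ti(OiPr)4 (cat.), D-(−)-diethyl tartrate (cat.), t-BuOOH, 4 Å molecular sieves, CH2Cl2, −20 °C
Reagents that add atoms: tert-butyl hydroperoxide, CC(C)(C)OO
Why: Sharpless asymmetric epoxidation with the D-tartrate should deliver oxygen to the alkene face that gives the (2R,3R)-epoxide, setting C8 and (before its inversion) C9 under reagent control, the remote C13 centre having no influence.

Step 4
Reactants: 4 (2R,3R)-epoxy alcohol; 5 isopropenylmagnesium bromide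
Product: 6 (2S,3R,6S)-1,2-diol carrying the isopropenyl group on C9
Conditions: CH2=C(CH3)MgBr (excess), CuI (cat.), THF, −30 to 0 °C; aqueous work-up
Reagents that add atoms: none
Why: Copper-catalysed SN2 opening of the 2,3-epoxy alcohol by the Grignard reagent should occur at the secondary C9 (the C8 end is quaternary) with inversion, which installs the dienophile, sets C9 and leaves the C8–O bond with retention.

Step 5
Reactants: 6 (2S,3R,6S)-1,2-diol
Product: 8 (2S)-2,2-disubstituted terminal epoxide, via monotosylate 7 (not isolated)
Conditions: NaH, 1-(p-toluenesulfonyl)imidazole, THF, 0 °C to rt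
Reagents that add atoms: none
Why: Selective sulfonylation of the primary hydroxyl followed by intramolecular Williamson closure by the tertiary alkoxide should give the epoxide with C8 unchanged, because its C–O bond is never broken.

Step 6
Reactants: 8 (2S)-terminal epoxide; 9 acetaldehyde N,N-dimethylhydrazone
Product: 11 lactol (both anomers), via hydroxy hydrazone 10 (not isolated)
Conditions: LiN(iPr)2, THF, 0 °C; then 8, 0 °C to rt; then aq. oxalic acid, Et2O, rt
Reagents that add atoms: water, O
Why: Aza-enolate alkylation (the lithiated hydrazone as an acetaldehyde enolate equivalent) should open the epoxide at its CH2 terminus C7, and mild hydrolysis frees the γ-hydroxy aldehyde as its lactol, the new anomeric centre being destroyed in the next step.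

Step 7
Reactants: 11 lactol; 12 2-(triphenylphosphoranylidene)propanal
Product: 13 (2E)-hydroxy enal
Conditions: toluene, 90 °C
Reagents that add atoms: none
Why: Wittig olefination of the ring-opened lactol with the stabilised ylide should give the (E)-2-methyl enal (C4=C5), and the neutral medium avoids oxa-Michael closure by the tertiary alcohol.

Step 8
Reactants: 13 (2E)-hydroxy enal; 14 methyltriphenylphosphonium bromide
Product: 15 (3E)-triene
Conditions: KN(SiMe3)2, THF, 0 °C; then 13, −78 to 0 °C
Reagents that add atoms: none
Why: Wittig methylenation of the aldehyde completes the (E)-1,3-diene (C2=C3–C4=C5) without touching the C4=C5 geometry or any stereocentre.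

Step 9
Reactants: 15 (3E)-triene
Product: 16 trans-fused octalin (rings A and B, C3=C4 alkene)
Conditions: toluene (0.01 M), BHT (cat.), base-washed sealed tube, 200 °C
Reagents that add atoms: none
Why: Thermal, concerted but asynchronous [4+2] cycloaddition, a type 1 intramolecular Diels–Alder reaction of an (E)-1,7,9-decatriene (the closest known class is the cyclisation of unactivated decatrienes to octalins), joins C2 to C1 and C5 to the fully substituted C10 in one event, helped by the Thorpe–Ingold effect of the quaternary C8 and branched C9 in the tether. Ring A is closed as the new cyclohexene of the cycloaddition itself (suprafacial six-electron closure across C2–C5 and C10–C1), and ring B by the same C5–C10 bond across the four-atom tether C6–C9 in the tether-anti (exo) mode with the forming ring in a chair. C5 and C10 are created together: the (E)-C4=C5 geometry and the anti transition state put H5 and the C20 methyl trans (trans-decalin), and the absolute sense follows from C8 and C9, because the chair that keeps the C9 side chain and the C8 oxygen equatorial (C17 axial, as in the target) avoids an axial C11 pointing into the incoming diene. The step needs trans over cis ring fusion and attack on one face of the isopropenyl group; the first should be secured by the C4 methyl, which is cis to C6 on the diene and is pressed against the tether in the syn (cis-fused) arrangement, the second by the equatorial preference at C9 just described. Regiochemistry is not in question because the isopropenyl group is the only alkene that can reach the diene through a six-membered array. The free tertiary alcohol should survive, since retro-ene cleavage of such homoallylic alcohols and dehydration in acid-free glass are far slower than the cyclisation at 200 °C.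

Step 10
Reactants: 16 trans-fused octalin; 17 N'-methylideneoctane-1-sulfonohydrazide
Product: 19 silyl-protected labdane-8,15-diol, via sulfonyl hydrazide 18 (not isolated)
Conditions: Fe(acac)3 (cat.), PhSiH3, THF/MeOH, rt; then MeOH, 60 °C
Reagents that add atoms: none
Why: Metal-hydride hydrogen-atom-transfer hydromethylation: the iron hydride should deliver H to C3, the tertiary C4 radical adds to the C=N of the formaldehyde hydrazone, and loss of sulfinate and N2 on warming leaves a methyl group, C4 becoming non-stereogenic so that no facial question arises.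

Step 11
Reactants: 19 silyl-protected labdane-8,15-diol
Product: 20 labdane-8,15-diol
Conditions: Bu4NF, THF, rt
Reagents that add atoms: none
Why: Fluoride-mediated desilylation frees the primary C15 hydroxyl without affecting the tertiary alcohol or any stereocentre.

Step 12
Reactants: 20 labdane-8,15-diol; 21 3-phenylpropanoyl chloride
Product: 22 target ester
Conditions: pyridine, DMAP (cat.), CH2Cl2, 0 °C
Reagents that add atoms: none
Why: Acylation with the acid chloride under nucleophilic catalysis should take place only at the unhindered primary hydroxyl, the tertiary C8 hydroxyl flanked by C9 and the axial methyl being unreactive under these conditions.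

Compound list
1 | (S)-citronellol, (3S)-3,7-dimethyloct-6-en-1-ol | C[C@H](CCO)CCC=C(C)C | starting material
2 | tert-butyl{[(3S)-3,7-dimethyloct-6-en-1-yl]oxy}dimethylsilane | C[C@H](CCO[Si](C)(C)C(C)(C)C)CCC=C(C)C | intermediate
3 | (2E,6S)-8-[(tert-butyldimethylsilyl)oxy]-2,6-dimethyloct-2-en-1-ol | C[C@H](CCO[Si](C)(C)C(C)(C)C)CC/C=C(\C)CO | intermediate
4 | [(2R,3R)-3-{(3S)-5-[(tert-butyldimethylsilyl)oxy]-3-methylpentyl}-2-methyloxiran-2-yl]methanol | OC[C@@]1(C)O[C@@H]1CC[C@H](C)CCO[Si](C)(C)C(C)(C)C | intermediate
5 | isopropenylmagnesium bromide (prop-1-en-2-ylmagnesium bromide) | CC(=C)[Mg]Br | starting material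
6 | (2S,3R,6S)-8-[(tert-butyldimethylsilyl)oxy]-2,6-dimethyl-3-(prop-1-en-2-yl)octane-1,2-diol | OC[C@@](C)(O)[C@@H](C(C)=C)CC[C@H](C)CCO[Si](C)(C)C(C)(C)C | intermediate
7 | 1-O-(p-toluenesulfonyl) derivative of diol 6 (primary monotosylate) | Cc1ccc(cc1)S(=O)(=O)OC[C@@](C)(O)[C@@H](C(C)=C)CC[C@H](C)CCO[Si](C)(C)C(C)(C)C | intermediate (not isolated)
8 | (2S)-2-methyl-2-{(3R,6S)-8-[(tert-butyldimethylsilyl)oxy]-2,6-dimethyloct-1-en-3-yl}oxirane | C1O[C@@]1(C)[C@@H](C(C)=C)CC[C@H](C)CCO[Si](C)(C)C(C)(C)C | intermediate
9 | acetaldehyde N,N-dimethylhydrazone | CC=NN(C)C | starting material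
10 | (4R,5R,8S)-10-[(tert-butyldimethylsilyl)oxy]-4-hydroxy-4,8-dimethyl-5-(prop-1-en-2-yl)decanal N,N-dimethylhydrazone | CN(C)N=CCC[C@@](C)(O)[C@@H](C(C)=C)CC[C@H](C)CCO[Si](C)(C)C(C)(C)C | intermediate (not isolated)
11 | (5R)-5-methyl-5-{(3R,6S)-8-[(tert-butyldimethylsilyl)oxy]-2,6-dimethyloct-1-en-3-yl}oxolan-2-ol (both anomers) | OC1CC[C@@](C)(O1)[C@@H](C(C)=C)CC[C@H](C)CCO[Si](C)(C)C(C)(C)C | intermediate
12 | 2-(triphenylphosphoranylidene)propanal | CC(C=O)=P(c1ccccc1)(c1ccccc1)c1ccccc1 | starting material
13 | (2E,6R,7R,10S)-12-[(tert-butyldimethylsilyl)oxy]-6-hydroxy-2,6,10-trimethyl-7-(prop-1-en-2-yl)dodec-2-enal | O=C/C(C)=C/CC[C@@](C)(O)[C@@H](C(C)=C)CC[C@H](C)CCO[Si](C)(C)C(C)(C)C | intermediate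
14 | methyltriphenylphosphonium bromide | [Br-].C[P+](c1ccccc1)(c1ccccc1)c1ccccc1 | starting material
15 | (3E,7R,8R,11S)-13-[(tert-butyldimethylsilyl)oxy]-3,7,11-trimethyl-8-(prop-1-en-2-yl)trideca-1,3-dien-7-ol | C=C/C(C)=C/CC[C@@](C)(O)[C@@H](C(C)=C)CC[C@H](C)CCO[Si](C)(C)C(C)(C)C | intermediate
16 | (1R,2R,4aS,8aS)-1-{(3S)-5-[(tert-butyldimethylsilyl)oxy]-3-methylpentyl}-2,5,8a-trimethyl-1,2,3,4,4a,7,8,8a-octahydronaphthalen-2-ol | C[C@H](CCO[Si](C)(C)C(C)(C)C)CC[C@@H]1[C@@]2(C)CCC=C(C)[C@@H]2CC[C@@]1(C)O | intermediate
17 | N'-methylideneoctane-1-sulfonohydrazide (formaldehyde N-octylsulfonylhydrazone) | C=NNS(=O)(=O)CCCCCCCC | starting material (reagent made beforehand, see remark)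
18 | N'-alkyl octane-1-sulfonohydrazide in which C4 of the decalin carries CH2–NH–NH–SO2C8H17 (C4 epimers) | C[C@H](CCO[Si](C)(C)C(C)(C)C)CC[C@@H]1[C@@]2(C)CCCC(C)(CNNS(=O)(=O)CCCCCCCC)[C@@H]2CC[C@@]1(C)O | intermediate (not isolated)
19 | (1R,2R,4aS,8aS)-1-{(3S)-5-[(tert-butyldimethylsilyl)oxy]-3-methylpentyl}-2,5,5,8a-tetramethyldecahydronaphthalen-2-ol | C[C@H](CCO[Si](C)(C)C(C)(C)C)CC[C@@H]1[C@@]2(C)CCCC(C)(C)[C@@H]2CC[C@@]1(C)O | intermediate
20 | (1R,2R,4aS,8aS)-1-[(3S)-5-hydroxy-3-methylpentyl]-2,5,5,8a-tetramethyldecahydronaphthalen-2-ol | C[C@H](CCO)CC[C@@H]1[C@@]2(C)CCCC(C)(C)[C@@H]2CC[C@@]1(C)O | intermediate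
21 | 3-phenylpropanoyl chloride | O=C(Cl)CCc1ccccc1 | starting material
22 | (3S)-5-[(1R,2R,4aS,8aS)-2-hydroxy-2,5,5,8a-tetramethyldecahydronaphthalen-1-yl]-3-methylpentyl 3-phenylpropanoate | C[C@H](CCOC(=O)CCc1ccccc1)CC[C@@H]1[C@@]2(C)CCCC(C)(C)[C@@H]2CC[C@@]1(C)O | target

Total step count: 12
Longest linear sequence: 12 steps, from (S)-citronellol 1 to 22

Steps most likely to fail

Step 9. The diene may add to the wrong face of the isopropenyl group or through the syn (cis-fused) arrangement, because the conformational preferences that steer it are small at 200 °C. Slow cyclisation could also let dehydration of the tertiary alcohol compete. The fallback sets out from triene 15 and replaces the pericyclic reaction by a metal-mediated stepwise [4+2]: a cationic monovalent-rhodium catalyst ([Rh(cod)Cl]2 with AgSbF6, CH2Cl2, 25 to 40 °C) should couple diene and alkene through a rhodacycle, a process known for unactivated diene–ene tethers. At this low temperature the same chair preferences weigh more. The fallback comes back to the route at octalin 16 and makes no new compound (F0).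

Step 10. The tertiary C4 radical is hindered, so hydrogen transfer to it (plain reduction of C3=C4) may outrun its addition to the hydrazone. The fallback sets out from octalin 16 and builds the second methyl by the classical two-stage route. Simmons–Smith cyclopropanation (Et2Zn, CH2I2, CH2Cl2, 0 °C) should give the cyclopropane-fused decalin F1. Hydrogenolysis (H2, PtO2, AcOH, rt) should then cleave the less substituted C3–CH2 bond and leave the gem-dimethyl group, coming back at 19.

Step 4. The hindered trisubstituted epoxide may be opened slowly, and attack at C8 or base-induced isomerisation may compete. The fallback sets out from epoxy alcohol 4 and brings in the three carbons as an alkyne. The alkynylalane Et2AlC≡CSiMe3 (from trimethylsilylacetylene, n-BuLi and Et2AlCl; toluene, 0 °C) should open the epoxide at C9 with inversion to give the silylalkynyl diol F2. K2CO3 in MeOH removes the C-silyl group to give the terminal alkyne F3. Zirconium-catalysed carboalumination (Me3Al, Cp2ZrCl2 cat., CH2Cl2, then water) adds methyl to the inner and hydrogen to the outer alkyne carbon, coming back at diol 6.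

Further compounds
F0 | step 9 | none | none
F1 | step 10 | cyclopropane-fused decalin (CH2 bridging C3 and C4 of 16, either face) | C[C@H](CCO[Si](C)(C)C(C)(C)C)CC[C@@H]1[C@@]2(C)CCC3CC3(C)[C@@H]2CC[C@@]1(C)O
F2 | step 4 | (2S,3R,6S)-8-[(tert-butyldimethylsilyl)oxy]-2,6-dimethyl-3-[(trimethylsilyl)ethynyl]octane-1,2-diol | OC[C@@](C)(O)[C@@H](C#C[Si](C)(C)C)CC[C@H](C)CCO[Si](C)(C)C(C)(C)C
F3 | step 4 | (2S,3R,6S)-8-[(tert-butyldimethylsilyl)oxy]-3-ethynyl-2,6-dimethyloctane-1,2-diol | OC[C@@](C)(O)[C@@H](C#C)CC[C@H](C)CCO[Si](C)(C)C(C)(C)C
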